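**Strategy.** Everything rests on disconnecting C5–C10 and C8–C9 of the decalin. One intramolecular Diels–Alder reaction of an open-chain, achiral aryl trienone then closes ring A (C1–C5, C10) and ring B (C5–C10) together and sets C5, C8, C9 and C10. The step exploits the run C8 (CHMe)–C9–C10 (quaternary) next to the fusion carbon C5 in ring B: the cis C8/C10 methyls and the trans fusion are encoded in an E,E-diene (C5–C8) and an E-enone (C9=C10), whose aroyl carbon C11 later becomes the chloroalkene carbon. The precursor 18 is the silyl-protected (2E,8E,10E)-aryl dodecatrienone, built by stereodefined olefination, cross-coupling and carbometalation.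

Key step: step 10

Remark 1: drimane numbering is used for the carbocycle (C4 = CMe2, C10 = angular C–Me, C11 = exocyclic carbon bound to the arene).
Remark 2: the target chloroalkene is E, with chlorine on the C8 side and the arene on the more crowded C10 side. Kinetic enolisation followed by a geometry-retaining exchange would place the arene on the C8 side (Z-chloride), so chloride is introduced by a stereoconvergent capture in step 13.
Remark 3: the E-enone is made by alkyne carbometalation because carbonyl olefination of a methyl ketone would give E/Z mixtures, and the IMDA is stereospecific in that geometry.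
Remark 4: short-lived species (carbocations, catalytic metal intermediates) are discussed in the Why lines and are not numbered.

Step 1
Reactants: 1 isobutyronitrile; 2 1-bromo-3-chloropropane
Product: 4 5-chloro-2,2-dimethylpentanenitrile, via lithiated isobutyronitrile 3 (not isolated)
Conditions: LDA (1.05 equiv), THF, −78 °C; then 2, −78 °C → rt
Reagents that add atoms: none
Why: Nitrile α-alkylation (SN2), in which the tertiary nitrile anion displaces bromide much faster than chloride, so the chloride survives as the handle for step 5.

Step 2
Reactants: 4 5-chloro-2,2-dimethylpentanenitrile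
Product: 6 5-chloro-2,2-dimethylpentanal, via N-aluminio aldimine 5 (not isolated)
Conditions: DIBAL-H (1.2 equiv), CH2Cl2, −78 °C; then 1 M aq. HCl, 0 °C
Reagents that add atoms: water, O
Why: DIBAL-H partial reduction of a nitrile, in which one hydride adds to the non-enolisable nitrile and the aluminium aldimine is hydrolysed to the aldehyde on acidic work-up.

Step 3
Reactants: 6 5-chloro-2,2-dimethylpentanal
Product: 7 (E)-6-chloro-1-iodo-3,3-dimethylhex-1-ene
Conditions: CrCl2 (6 equiv), CHI3 (2 equiv), THF, 0 °C → rt
Reagents that add atoms: iodoform, IC(I)I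
Why: Takai–Utimoto iodo-olefination, in which the gem-dichromium carbenoid adds to the aldehyde and eliminates to the E-iodoalkene (the quaternary α-carbon reinforces the E preference) while the alkyl chloride is inert to chromium(II).

Step 4
Reactants: 7 (E)-6-chloro-1-iodo-3,3-dimethylhex-1-ene; 8 (E)-prop-1-en-1-ylboronic acid
Product: 9 (5E,7E)-1-chloro-4,4-dimethylnona-5,7-diene
Conditions: Pd(PPh3)4 (5 mol%), 2 M aq. KOH, THF, 50 °C
Reagents that add atoms: none
Why: Suzuki–Miyaura alkenyl–alkenyl coupling proceeds with retention at both partners, so the E,E-diene geometry is inherited from 7 and 8, and Pd(0)/PPh3 leaves the primary chloride alone.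

Step 5
Reactants: 9 (5E,7E)-1-chloro-4,4-dimethylnona-5,7-diene
Product: 10 (7E,9E)-6,6-dimethylundeca-7,9-dien-1-yne
Conditions: lithium acetylide–ethylenediamine complex (2 equiv), DMSO, rt
Reagents that add atoms: lithium acetylide–ethylenediamine complex, [Li]C#C.NCCN
Why: SN2 alkylation of acetylide at the unhindered primary chloride in DMSO, under which the non-acidic diene is untouched and the terminal alkyne does not migrate at room temperature.

Step 6
Reactants: 10 (7E,9E)-6,6-dimethylundeca-7,9-dien-1-yne
Product: 12 (1E,7E,9E)-1-iodo-2,6,6-trimethylundeca-1,7,9-triene, via alkenyldimethylalane 11 (not isolated)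
Conditions: Me3Al (2.5 equiv), Cp2ZrCl2 (0.25 equiv), CH2Cl2, 0 °C → rt; then I2 (1.2 equiv), THF, −30 → 0 °C
Reagents that add atoms: trimethylaluminium, C[Al](C)C; iodine, II
Why: Negishi zirconium-catalysed carboalumination adds Me–Al syn across the terminal alkyne with methyl on the internal carbon, and iodinolysis with retention gives the E-iodoalkene, while 1,2-disubstituted alkenes are not carbometalated.

Step 7
Reactants: 13 3-methoxysalicylic acid
Product: 15 2-hydroxy-N,3-dimethoxy-N-methylbenzamide, via acyl imidazolide 14 (not isolated)
Conditions: CDI (1.1 equiv), THF, rt; then MeNH(OMe)·HCl (1.3 equiv), rt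
Reagents that add atoms: N,O-dimethylhydroxylamine hydrochloride, CNOC.Cl
Why: CDI amidation, in which the acid is activated as the acyl imidazolide and acylates the hydroxylamine while the hydrogen-bonded phenol is a much poorer nucleophile.

Step 8
Reactants: 15 2-hydroxy-N,3-dimethoxy-N-methylbenzamide
Product: 16 2-[(tert-butyldimethylsilyl)oxy]-N,3-dimethoxy-N-methylbenzamide
Conditions: TBSCl (1.3 equiv), imidazole (2.5 equiv), DMF, rt
Reagents that add atoms: tert-butyldimethylsilyl chloride, CC(C)(C)[Si](C)(C)Cl
Why: Imidazole-promoted O-silylation of the phenol gives an ether that blocks phenoxide chemistry (oxa-Michael closure of the later enone, chelation in the key step) and is removed by fluoride at the end.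

Step 9
Reactants: 12 (1E,7E,9E)-1-iodo-2,6,6-trimethylundeca-1,7,9-triene; 16 2-[(tert-butyldimethylsilyl)oxy]-N,3-dimethoxy-N-methylbenzamide
Product: 18 (2E,8E,10E)-1-{2-[(tert-butyldimethylsilyl)oxy]-3-methoxyphenyl}-3,7,7-trimethyldodeca-2,8,10-trien-1-one, via alkenyllithium 17 (not isolated)
Conditions: t-BuLi (2.05 equiv), Et2O, −78 °C; then 16 (1.1 equiv), THF, −78 °C; sat. aq. NH4Cl at −78 °C
Reagents that add atoms: none
Why: Lithium–iodine exchange retains the alkene geometry of 12 (which becomes the E-enone), and the Weinreb ketone synthesis stops at the chelated tetrahedral adduct, which is quenched cold so that silyl transfer to the alkoxide cannot set in.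

Step 10
Reactants: 18 (2E,8E,10E)-1-{2-[(tert-butyldimethylsilyl)oxy]-3-methoxyphenyl}-3,7,7-trimethyldodeca-2,8,10-trien-1-one
Product: 19 {2-[(tert-butyldimethylsilyl)oxy]-3-methoxyphenyl}[(1S,2S,4aS,8aS)-2,5,5,8a-tetramethyl-1,2,4a,5,6,7,8,8a-octahydronaphthalen-1-yl]methanone
Conditions: (S)-o-tolyl-CBS oxazaborolidine (20 mol%), AlBr3 (16 mol%), CH2Cl2, −78 → −20 °C
Reagents that add atoms: none
Why: Lewis-acid activation of the ketone by the cationic oxazaborolidine lowers the enone LUMO, and the E,E-diene adds in a concerted, asynchronous, suprafacial [4+2] (intramolecular Diels–Alder reaction of an (E,E,E)-1,7,9-decatrien-3-one); the closest known reaction type is the oxazaborolidinium-catalysed enantioselective Diels–Alder reaction of α,β-unsaturated carbonyl compounds, which has intramolecular versions. Ring B (C5–C10) is the cyclohexene made by the new bonds C5–C10 and C8–C9, and ring A (C1–C5 and C10) closes through the same C5–C10 bond in an exo-type six-ring closure with the C1–C4 tether folded as a chair. C5 and C8 are related by the E,E-diene (C4 and the C8 methyl come out cis), C9 and C10 by the E-enone (aroyl and C10 methyl cis), and the carbonyl-endo, tether-exo arrangement puts these four groups on one face, hence the trans fusion with 8β-methyl and 9β-aroyl. The absolute sense comes from the catalyst, which should hold the ketone by its oxygen with a C9–H···O contact and screen one enone face with an aryl group, so that the diene adds to the C9 Si/C10 Re face; the (S)-catalyst is the first choice from this model, its antipode gives the mirror image, and the sense is to be confirmed on 19. The step needs endo over exo selectivity and one enantioface: Lewis-acid catalysis strengthens the endo preference, the ortho-silyloxy group keeps the arene twisted so that the ketone binds the catalyst at one point and stays reactive, and the gem-dimethyl group at C4 favours the folded rotamer.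

Step 11
Reactants: 19 the octalin ketone
Product: 20 {2-[(tert-butyldimethylsilyl)oxy]-3-methoxyphenyl}[(1S,2S,4aS,8aS)-2,5,5,8a-tetramethyldecahydronaphthalen-1-yl]methanone
Conditions: H2 (1–4 atm), 5% Pt/C, EtOAc, rt
Reagents that add atoms: none
Why: Heterogeneous catalytic hydrogenation saturates the only alkene (C6=C7), and platinum in a neutral aprotic solvent is chosen because it causes little double-bond migration toward C8 and leaves the hindered aryl ketone and the silyl ether alone.

Step 12
Reactants: 20 the decalin ketone
Product: 21 (Z)-{2-[(tert-butyldimethylsilyl)oxy]-3-methoxyphenyl}[(2S,4aS,8aS)-2,5,5,8a-tetramethyloctahydronaphthalen-1(2H)-ylidene]methyl trifluoromethanesulfonate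
Conditions: Tf2O (1.5 equiv), 2,6-di-tert-butyl-4-methylpyridine (2 equiv), ClCH2CH2Cl, 0 → 50 °C
Reagents that add atoms: triflic anhydride, O=S(=O)(OS(=O)(=O)C(F)(F)F)C(F)(F)F
Why: Electrophilic enol triflate formation (carbonyl O-triflylation, then loss of H9, the only α-hydrogen) forms no enolate, so the silyl group cannot migrate to an enolate oxygen; the Z isomer (triflate on the C10 side, arene away from the C1 methylene) should prevail, and either isomer serves in step 13.

Step 13
Reactants: 21 the enol triflate
Product: 22 tert-butyl(2-{(E)-chloro[(2S,4aS,8aS)-2,5,5,8a-tetramethyloctahydronaphthalen-1(2H)-ylidene]methyl}-6-methoxyphenoxy)dimethylsilane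
Conditions: n-Bu4NCl (5 equiv), 2,6-di-tert-butyl-4-methylpyridine (0.2 equiv), (CF3)2CHOH/CH2Cl2 1:1, 40 °C
Reagents that add atoms: tetrabutylammonium chloride, CCCC[N+](CCCC)(CCCC)CCCC.[Cl-]
Why: Proposed new method: ionisation of the crowded α-aryl enol triflate in the strongly ionising, non-nucleophilic alcohol should give the linear, aryl-stabilised vinyl cation at C11 (arene perpendicular to the alkene plane, empty orbital in that plane), and chloride should enter in the plane from the open C8 side (equatorial H) and not from the C10 side (C1 methylene, departing triflate), so that both triflate isomers converge on the E-chloride with chlorine next to C8 and the arene next to C10, a geometry that a retentive exchange from the Z-triflate would not give and that should persist because chloride is too poor a leaving group to re-ionise; the closest known reaction type is SN1 solvolysis of α-arylvinyl triflates and halides with capture of the vinyl cation by an added nucleophile on the side of the smaller β-substituent.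

Step 14
Reactants: 22 the silyl-protected chloroalkene
Product: 23 2-{(E)-chloro[(2S,4aS,8aS)-2,5,5,8a-tetramethyloctahydronaphthalen-1(2H)-ylidene]methyl}-6-methoxyphenol
Conditions: TBAF (1.1 equiv), THF, 0 °C; sat. aq. NH4Cl
Reagents that add atoms: none
Why: Fluoride-induced desilylation of the aryl silyl ether is fast under neutral to weakly basic conditions, in which the fully substituted chloroalkene can neither eliminate nor isomerise.

Step 15
Reactants: 23 the phenol
Product: 24 2-{(E)-chloro[(2S,4aS,8aS)-2,5,5,8a-tetramethyloctahydronaphthalen-1(2H)-ylidene]methyl}-6-methoxycyclohexa-2,5-diene-1,4-dione (CNP0249629.1)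
Conditions: O2 (1 atm), Co(salen) (salcomine, 10 mol%), MeCN, rt
Reagents that add atoms: dioxygen, O=O
Why: Salcomine-catalysed aerobic oxidation of a 2,6-disubstituted phenol with a free para position gives the para-quinone (phenoxyl radical, C–O bond formation para to the OH, loss of water), which is the 2-methoxy-6-alkenyl-1,4-benzoquinone.

**Compound list**

1 | isobutyronitrile | CC(C)C#N | starting material
2 | 1-bromo-3-chloropropane | ClCCCBr | starting material
3 | 2-lithio-2-methylpropanenitrile | [Li]C(C)(C)C#N | intermediate
4 | 5-chloro-2,2-dimethylpentanenitrile | N#CC(C)(C)CCCCl | intermediate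
5 | N-(diisobutylalumanyl)-5-chloro-2,2-dimethylpentan-1-imine | CC(C)C[Al](CC(C)C)N=CC(C)(C)CCCCl | intermediate
6 | 5-chloro-2,2-dimethylpentanal | O=CC(C)(C)CCCCl | intermediate
7 | (E)-6-chloro-1-iodo-3,3-dimethylhex-1-ene | I/C=C/C(C)(C)CCCCl | intermediate
8 | (E)-prop-1-en-1-ylboronic acid | C/C=C/B(O)O | starting material
9 | (5E,7E)-1-chloro-4,4-dimethylnona-5,7-diene | ClCCCC(C)(C)/C=C/C=C/C | intermediate
10 | (7E,9E)-6,6-dimethylundeca-7,9-dien-1-yne | C#CCCCC(C)(C)/C=C/C=C/C | intermediate
11 | dimethyl[(1E,7E,9E)-2,6,6-trimethylundeca-1,7,9-trien-1-yl]alumane | C[Al](C)/C=C(\C)CCCC(C)(C)/C=C/C=C/C | intermediate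
12 | (1E,7E,9E)-1-iodo-2,6,6-trimethylundeca-1,7,9-triene | I/C=C(\C)CCCC(C)(C)/C=C/C=C/C | intermediate
13 | 3-methoxysalicylic acid | COc1cccc(C(=O)O)c1O | starting material
14 | (2-hydroxy-3-methoxyphenyl)(1H-imidazol-1-yl)methanone | COc1cccc(C(=O)n2ccnc2)c1O | intermediate
15 | 2-hydroxy-N,3-dimethoxy-N-methylbenzamide | CON(C)C(=O)c1cccc(OC)c1O | intermediate
16 | 2-[(tert-butyldimethylsilyl)oxy]-N,3-dimethoxy-N-methylbenzamide | CON(C)C(=O)c1cccc(OC)c1O[Si](C)(C)C(C)(C)C | intermediate
17 | [(1E,7E,9E)-2,6,6-trimethylundeca-1,7,9-trien-1-yl]lithium | [Li]/C=C(\C)CCCC(C)(C)/C=C/C=C/C | intermediate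
18 | (2E,8E,10E)-1-{2-[(tert-butyldimethylsilyl)oxy]-3-methoxyphenyl}-3,7,7-trimethyldodeca-2,8,10-trien-1-one | C/C=C/C=C/C(C)(C)CCC/C(C)=C/C(=O)c1cccc(OC)c1O[Si](C)(C)C(C)(C)C | intermediate
19 | {2-[(tert-butyldimethylsilyl)oxy]-3-methoxyphenyl}[(1S,2S,4aS,8aS)-2,5,5,8a-tetramethyl-1,2,4a,5,6,7,8,8a-octahydronaphthalen-1-yl]methanone | O=C(c1cccc(OC)c1O[Si](C)(C)C(C)(C)C)[C@H]1[C@@H](C)C=C[C@H]2C(C)(C)CCC[C@]12C | intermediate
20 | {2-[(tert-butyldimethylsilyl)oxy]-3-methoxyphenyl}[(1S,2S,4aS,8aS)-2,5,5,8a-tetramethyldecahydronaphthalen-1-yl]methanone | O=C(c1cccc(OC)c1O[Si](C)(C)C(C)(C)C)[C@H]1[C@@H](C)CC[C@H]2C(C)(C)CCC[C@]12C | intermediate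
21 | (Z)-{2-[(tert-butyldimethylsilyl)oxy]-3-methoxyphenyl}[(2S,4aS,8aS)-2,5,5,8a-tetramethyloctahydronaphthalen-1(2H)-ylidene]methyl trifluoromethanesulfonate (expected major isomer drawn; the E isomer is equally usable) | COc1cccc(/C(OS(=O)(=O)C(F)(F)F)=C2\[C@@H](C)CC[C@H]3C(C)(C)CCC[C@]23C)c1O[Si](C)(C)C(C)(C)C | intermediate
22 | tert-butyl(2-{(E)-chloro[(2S,4aS,8aS)-2,5,5,8a-tetramethyloctahydronaphthalen-1(2H)-ylidene]methyl}-6-methoxyphenoxy)dimethylsilane | COc1cccc(/C(Cl)=C2/[C@@H](C)CC[C@H]3C(C)(C)CCC[C@]23C)c1O[Si](C)(C)C(C)(C)C | intermediate
23 | 2-{(E)-chloro[(2S,4aS,8aS)-2,5,5,8a-tetramethyloctahydronaphthalen-1(2H)-ylidene]methyl}-6-methoxyphenol | COc1cccc(/C(Cl)=C2/[C@@H](C)CC[C@H]3C(C)(C)CCC[C@]23C)c1O | intermediate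
24 | 2-{(E)-chloro[(2S,4aS,8aS)-2,5,5,8a-tetramethyloctahydronaphthalen-1(2H)-ylidene]methyl}-6-methoxycyclohexa-2,5-diene-1,4-dione | COC1=CC(=O)C=C(/C(Cl)=C2/[C@@H](C)CC[C@H]3C(C)(C)CCC[C@]23C)C1=O | target

**Step count.** Total: 15 steps. Longest linear sequence: 13 steps (steps 1–6, then 9–15); the arene branch (steps 7–8) joins at step 9.

**Steps most likely to fail**

Step 13. The triflate may ionise too slowly, because the silyloxy arene is only a moderate donor. The cation may also be captured from both sides or by the solvent, so that control of the alkene geometry is lost. The fallback uses known chemistry and sets out from 21: the triflate is exchanged for chloride by palladium catalysis (Pd2(dba)3, t-BuBrettPhos, KCl, KF, 1,4-dioxane, 110 °C), an established conversion of alkenyl triflates into alkenyl chlorides. Oxidative addition places palladium on the C10 side, and the known E/Z isomerisation of α-aryl alkenylpalladium(II) species should let the bulky metal move to the C8 side before the slow C–Cl reductive elimination. The route is rejoined at 22, and the detour passes through no new isolable compound (F0).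

Step 10. Turnover of the chiral catalyst may be too slow for a β,β-disubstituted enone whose C5–C10 bond forms between two crowded carbons. At the higher temperature then needed, facial and endo/exo selectivity would erode. The fallback sets out from 18: the cyclisation is promoted by a stoichiometric achiral Lewis acid (MeAlCl2, CH2Cl2, −78 → 0 °C), which should give the racemate, that is 19 together with its mirror image ent-19 F1. The enantiomers are separated by preparative chromatography on a chiral stationary phase, and 19 rejoins the route before step 11.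

Step 12. O-Triflylation of the very hindered, twisted aryl ketone may stall, or traces of triflic acid may strip the silyl ether on prolonged heating. The fallback sets out from 20: the ketone is deprotonated at C9 with KHMDS (THF, −78 °C) to the potassium enolate F2, expected as the Z isomer with the arene away from C10. It is sulfonylated at oxygen at −78 °C with N-(5-chloropyridin-2-yl)triflimide before aryl-to-enolate silyl transfer can compete, which returns to the route at 21.

**Further compounds**

F1 | step 10 | {2-[(tert-butyldimethylsilyl)oxy]-3-methoxyphenyl}[(1R,2R,4aR,8aR)-2,5,5,8a-tetramethyl-1,2,4a,5,6,7,8,8a-octahydronaphthalen-1-yl]methanone (ent-19) | O=C(c1cccc(OC)c1O[Si](C)(C)C(C)(C)C)[C@@H]1[C@H](C)C=C[C@@H]2C(C)(C)CCC[C@@]12C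
F2 | step 12 | potassium (Z)-{2-[(tert-butyldimethylsilyl)oxy]-3-methoxyphenyl}[(2S,4aS,8aS)-2,5,5,8a-tetramethyloctahydronaphthalen-1(2H)-ylidene]methanolate | COc1cccc(/C([O-])=C2\[C@@H](C)CC[C@H]3C(C)(C)CCC[C@]23C)c1O[Si](C)(C)C(C)(C)C.[K+]
F0 | step 13 | none | none
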